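**Plan**
- Retrosynthesis: the 5-O and 4'-O benzyl bonds are cut last and C3–OH is traced back to C3–I. The pyranone O1–C2 bond is then cut, opening ring C to an aryl ynone, which is cut at C4–C3 into an aryl aldehyde and an arylacetylide. The formyl carbon and the two flanking C–O bonds of ring A lead back to 1,2,3-trimethoxybenzene.
- Enabling feature: the acyl-bearing ring-A carbon (future C4a) lies between two carbons carrying identical benzyloxy groups (future C8a and C5). C6, C7 and C8 are methoxylated and no ring CH remains, so either oxygen can become O1 while the other stays as the masked 5-OH.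
- Forward order: ring A is fully oxygenated, formylated and benzylated; ring B is joined as its acetylide; ring C is closed last by iodonium-triggered O-attack on the alkyne. The iodine left at C3 is then exchanged for hydroxyl and the benzyl ethers are removed.
- Stereochemistry: the target is planar and achiral. The only stereocentre met on the way, the propargylic carbinol, is made racemic and erased by oxidation.

Key step: step 8

Assumption: the target SMILES holds no stereocentre, so the single-enantiomer requirement is met by the achiral compound itself and no asymmetric step is planned.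

**Step 1**
Reactants: 1 1,2,3-trimethoxybenzene
Product: 2 1,5-dibromo-2,3,4-trimethoxybenzene
Conditions: NBS (2.2 equiv), MeCN, 0 °C → 50 °C
Reagents that add atoms: N-bromosuccinimide, O=C1CCC(=O)N1Br
Why: Electrophilic aromatic bromination; C4 and C6 are each ortho/para to two methoxy groups whereas C5 is activated only by the twisted central methoxy group, so double substitution should give the 4,6-dibromide.

**Step 2**
Reactants: 2 1,5-dibromo-2,3,4-trimethoxybenzene
Product: 3 4,5,6-trimethoxybenzene-1,3-diol
Conditions: Pd2(dba)3 (cat.), t-BuXPhos, KOH, 1,4-dioxane/H2O, 100 °C, Ar; then aq. HCl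
Reagents that add atoms: potassium hydroxide, [K+].[OH-]
Why: Palladium-catalysed hydroxylation of aryl bromides (C–O cross-coupling with hydroxide) under a bulky biarylphosphine tolerates electron-rich, ortho-alkoxy bromides and should exchange both bromines under air-free conditions.

**Step 3**
Reactants: 3 4,5,6-trimethoxybenzene-1,3-diol
Product: 5 2,6-dihydroxy-3,4,5-trimethoxybenzaldehyde, via aryl iminium chloride 4 (not isolated)
Conditions: POCl3, DMF, EtOAc, 0 °C → rt; then H2O, 50 °C
Reagents that add atoms: N,N-dimethylformamide, CN(C)C=O; water, O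
Why: Vilsmeier–Haack formylation; the only ring CH is ortho to both hydroxyls and para to a methoxy group (a phloroglucinol-like position), so C-formylation can occur only there, and hydrolysis of the iminium salt should give the hydrogen-bonded aldehyde.

**Step 4**
Reactants: 5 2,6-dihydroxy-3,4,5-trimethoxybenzaldehyde; 6 benzyl bromide
Product: 7 2,6-bis(benzyloxy)-3,4,5-trimethoxybenzaldehyde
Conditions: 6 (2.4 equiv), K2CO3, Bu4NI (cat.), DMF, 60 °C
Reagents that add atoms: none
Why: Williamson ether synthesis; both phenols should be O-benzylated because no ring CH is left for C-alkylation and the aldehyde is inert to carbonate.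

**Step 5**
Reactants: 8 4-(benzyloxy)benzaldehyde
Product: 9 1-(benzyloxy)-4-ethynylbenzene
Conditions: dimethyl (1-diazo-2-oxopropyl)phosphonate, K2CO3, MeOH, rt
Reagents that add atoms: dimethyl (1-diazo-2-oxopropyl)phosphonate, COP(=O)(OC)C(=[N+]=[N-])C(C)=O
Why: Ohira–Bestmann (Seyferth–Gilbert) homologation turns a non-enolisable aryl aldehyde into the terminal alkyne in one step and leaves the benzyl ether untouched.

**Step 6**
Reactants: 9 1-(benzyloxy)-4-ethynylbenzene; 7 2,6-bis(benzyloxy)-3,4,5-trimethoxybenzaldehyde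
Product: 11 rac-1-[2,6-bis(benzyloxy)-3,4,5-trimethoxyphenyl]-3-[4-(benzyloxy)phenyl]prop-2-yn-1-ol, via lithium arylacetylide 10 (not isolated)
Conditions: n-BuLi, THF, −78 °C; then 7, −78 → 0 °C; H2O
Reagents that add atoms: none
Why: 1,2-Addition of a lithium acetylide to a non-enolisable aryl aldehyde; the carbinol centre is formed racemic on purpose because the next step removes it.

**Step 7**
Reactants: 11 rac-1-[2,6-bis(benzyloxy)-3,4,5-trimethoxyphenyl]-3-[4-(benzyloxy)phenyl]prop-2-yn-1-ol
Product: 12 1-[2,6-bis(benzyloxy)-3,4,5-trimethoxyphenyl]-3-[4-(benzyloxy)phenyl]prop-2-yn-1-one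
Conditions: activated MnO2 (excess), CH2Cl2, rt
Reagents that add atoms: none
Why: Manganese dioxide oxidation of a benzylic, propargylic secondary alcohol to the ynone under neutral conditions that spare the benzyl ethers.

**Step 8**
Reactants: 12 1-[2,6-bis(benzyloxy)-3,4,5-trimethoxyphenyl]-3-[4-(benzyloxy)phenyl]prop-2-yn-1-one; 13 iodine monochloride
Product: 15 5-(benzyloxy)-2-[4-(benzyloxy)phenyl]-3-iodo-6,7,8-trimethoxy-4H-chromen-4-one, via O-benzyl oxonium chloride 14 (not isolated)
Conditions: 13 (1.2 equiv), CH2Cl2, −78 °C; aq. Na2S2O3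
Reagents that add atoms: none
Why: ICl delivers I+ to the ynone triple bond, giving an iodonium ion whose positive charge is best supported at the alkyne carbon bearing the 4-benzyloxyphenyl ring. One of the two ortho benzyloxy oxygens attacks that carbon anti to iodine, forming O1–C2 and closing the pyranone ring in a 6-endo-dig mode to oxonium 14, and chloride then removes the benzyl group at its benzylic carbon (as benzyl chloride) to leave the neutral 3-iodoflavone. The closest known reaction type is the ICl-induced iodocyclisation–dealkylation of 2-alkoxyaryl ynones to 3-iodochromones and 3-iodoflavones. No stereocentre is formed, so no stereocontrol is needed. The step needs 6-endo over 5-exo closure, which the cation-stabilising para-alkoxyaryl group on the attacked carbon and the conjugated pyranone product secure, and it needs no choice between the ring-A oxygens because the benzyloxy groups flanking the acyl-bearing carbon are identical and ring A has no free CH. Only the ortho benzyloxy oxygens can reach the alkyne and the benzylic carbon is the better site for chloride attack than a methyl carbon, while −78 °C and near-stoichiometric ICl should keep iodination of ring B in check.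

**Step 9**
Reactants: 15 5-(benzyloxy)-2-[4-(benzyloxy)phenyl]-3-iodo-6,7,8-trimethoxy-4H-chromen-4-one
Product: 18 5-(benzyloxy)-2-[4-(benzyloxy)phenyl]-3-hydroxy-6,7,8-trimethoxy-4H-chromen-4-one, via flavon-3-ylmagnesium chloride 16 (not isolated), via dimethyl flavon-3-ylboronate 17 (not isolated)
Conditions: i-PrMgCl·LiCl, THF, −40 °C; B(OMe)3, −40 → 0 °C; AcOH, 30% aq. H2O2, 0 °C → rt
Reagents that add atoms: hydrogen peroxide, OO
Why: Iodine–magnesium exchange at the sp2 C3–I bond should give the carbonyl-stabilised 3-magnesiated flavone at low temperature, which is trapped as the boronate and oxidised by peroxide through 1,2-migration of C3 from boron to oxygen (halogen–metal exchange, borylation, oxidation), the borate–peroxide sequence established for C3-metalated flavones.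

**Step 10**
Reactants: 18 5-(benzyloxy)-2-[4-(benzyloxy)phenyl]-3-hydroxy-6,7,8-trimethoxy-4H-chromen-4-one
Product: 19 3,5-dihydroxy-2-(4-hydroxyphenyl)-6,7,8-trimethoxy-4H-chromen-4-one
Conditions: H2 (1 atm), 10% Pd/C, EtOAc/MeOH, rt
Reagents that add atoms: none
Why: Catalytic hydrogenolysis of the two aryl benzyl ethers; the pyranone C2=C3 bond of a flavonol and the methyl ethers should not be touched at 1 atm and room temperature.

**Compound list**
1 | 1,2,3-trimethoxybenzene | COc1cccc(OC)c1OC | starting material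
2 | 1,5-dibromo-2,3,4-trimethoxybenzene | COc1c(Br)cc(Br)c(OC)c1OC | intermediate
3 | 4,5,6-trimethoxybenzene-1,3-diol | COc1c(O)cc(O)c(OC)c1OC | intermediate
4 | N-[(2,6-dihydroxy-3,4,5-trimethoxyphenyl)methylidene]-N-methylmethanaminium chloride | C[N+](C)=Cc1c(O)c(OC)c(OC)c(OC)c1O.[Cl-] | intermediate (not isolated)
5 | 2,6-dihydroxy-3,4,5-trimethoxybenzaldehyde | O=Cc1c(O)c(OC)c(OC)c(OC)c1O | intermediate
6 | benzyl bromide | BrCc1ccccc1 | starting material
7 | 2,6-bis(benzyloxy)-3,4,5-trimethoxybenzaldehyde | O=Cc1c(OCc2ccccc2)c(OC)c(OC)c(OC)c1OCc1ccccc1 | intermediate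
8 | 4-(benzyloxy)benzaldehyde | O=Cc1ccc(OCc2ccccc2)cc1 | starting material
9 | 1-(benzyloxy)-4-ethynylbenzene | C#Cc1ccc(OCc2ccccc2)cc1 | intermediate
10 | lithium [4-(benzyloxy)phenyl]acetylide | [Li]C#Cc1ccc(OCc2ccccc2)cc1 | intermediate (not isolated)
11 | rac-1-[2,6-bis(benzyloxy)-3,4,5-trimethoxyphenyl]-3-[4-(benzyloxy)phenyl]prop-2-yn-1-ol (racemic carbinol) | OC(C#Cc1ccc(OCc2ccccc2)cc1)c1c(OCc2ccccc2)c(OC)c(OC)c(OC)c1OCc1ccccc1 | intermediate
12 | 1-[2,6-bis(benzyloxy)-3,4,5-trimethoxyphenyl]-3-[4-(benzyloxy)phenyl]prop-2-yn-1-one | O=C(C#Cc1ccc(OCc2ccccc2)cc1)c1c(OCc2ccccc2)c(OC)c(OC)c(OC)c1OCc1ccccc1 | intermediate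
13 | iodine monochloride | ClI | starting material
14 | 1-benzyl-5-(benzyloxy)-2-[4-(benzyloxy)phenyl]-3-iodo-6,7,8-trimethoxy-4-oxo-4H-chromen-1-ium chloride (O1-benzyl oxonium) | O=C1C(I)=C(c2ccc(OCc3ccccc3)cc2)[O+](Cc2ccccc2)c2c(OC)c(OC)c(OC)c(OCc3ccccc3)c12.[Cl-] | intermediate (not isolated)
15 | 5-(benzyloxy)-2-[4-(benzyloxy)phenyl]-3-iodo-6,7,8-trimethoxy-4H-chromen-4-one | O=c1c(I)c(-c2ccc(OCc3ccccc3)cc2)oc2c(OC)c(OC)c(OC)c(OCc3ccccc3)c12 | intermediate
16 | {5-(benzyloxy)-2-[4-(benzyloxy)phenyl]-6,7,8-trimethoxy-4-oxo-4H-chromen-3-yl}magnesium chloride | O=c1c([Mg]Cl)c(-c2ccc(OCc3ccccc3)cc2)oc2c(OC)c(OC)c(OC)c(OCc3ccccc3)c12 | intermediate (not isolated)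
17 | dimethyl {5-(benzyloxy)-2-[4-(benzyloxy)phenyl]-6,7,8-trimethoxy-4-oxo-4H-chromen-3-yl}boronate | O=c1c(B(OC)OC)c(-c2ccc(OCc3ccccc3)cc2)oc2c(OC)c(OC)c(OC)c(OCc3ccccc3)c12 | intermediate (not isolated)
18 | 5-(benzyloxy)-2-[4-(benzyloxy)phenyl]-3-hydroxy-6,7,8-trimethoxy-4H-chromen-4-one | O=c1c(O)c(-c2ccc(OCc3ccccc3)cc2)oc2c(OC)c(OC)c(OC)c(OCc3ccccc3)c12 | intermediate
19 | 3,5-dihydroxy-2-(4-hydroxyphenyl)-6,7,8-trimethoxy-4H-chromen-4-one (3,5,4'-trihydroxy-6,7,8-trimethoxyflavone) | COc1c(OC)c(O)c2c(=O)c(O)c(-c3ccc(O)cc3)oc2c1OC | target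

**Step count and risks**
Total step count: 10. Longest linear sequence: 9 steps (steps 1–4 and 6–10 from 1,2,3-trimethoxybenzene); the alkyne arm (step 5) joins at step 6.

Steps most likely to fail:

Step 8. Iodination of the alkoxy-activated B ring may compete with alkyne activation, the closure may go 5-exo to an aurone-type iodoalkylidene, or the benzyl cation may be captured by an arene instead of chloride. The fallback sets out from 12 and closes the same O1–C2 bond by conjugate addition of a free phenol. Chelation-directed cleavage of one ortho benzyl ether with MgBr2·OEt2 (toluene/Et2O) should give 1-[2-(benzyloxy)-6-hydroxy-3,4,5-trimethoxyphenyl]-3-[4-(benzyloxy)phenyl]prop-2-yn-1-one F1. A DMAP-catalysed 6-endo oxa-Michael cyclisation (DMF, rt) should then give 5-(benzyloxy)-2-[4-(benzyloxy)phenyl]-6,7,8-trimethoxy-4H-chromen-4-one F2. Deprotonation at C3 with LDA (THF, −78 °C) should give {5-(benzyloxy)-2-[4-(benzyloxy)phenyl]-6,7,8-trimethoxy-4-oxo-4H-chromen-3-yl}lithium F3, and trapping with B(OMe)3 returns to the route at boronate 17, which is oxidised to 18 as in step 9.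

Step 9. The C3-magnesiated pyranone may ring-open by β-elimination of the O1 phenoxide, the Grignard reagent may add to the C4 carbonyl, or the metalated species may be protonated before borate capture. The fallback sets out from 15 and replaces metalation by C–O cross-coupling. A copper-catalysed Ullmann-type etherification of the vinylic iodide with benzyl alcohol (CuI, 3,4,7,8-tetramethyl-1,10-phenanthroline, Cs2CO3, toluene, 90 °C) should give 3,5-bis(benzyloxy)-2-[4-(benzyloxy)phenyl]-6,7,8-trimethoxy-4H-chromen-4-one F4. Hydrogenolysis of all three benzyl ethers (H2, Pd/C, EtOAc/MeOH) then rejoins the route at 19.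

Step 2. The second C–O coupling may stall once the very electron-rich bromophenoxide has formed, hydrodebromination may intervene, or the resorcinol may be oxidised by air in hot base. The fallback sets out from 2 and installs the oxygens through carbon–boron bonds. Double Miyaura borylation (B2pin2, Pd(dppf)Cl2, KOAc, 1,4-dioxane, 90 °C) should give 2,2'-(4,5,6-trimethoxy-1,3-phenylene)bis(4,4,5,5-tetramethyl-1,3,2-dioxaborolane) F5. Brief oxidation (Oxone, acetone/H2O, 0 °C) rejoins the route at 3.

**Further compounds**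
F1 | step 8 | 1-[2-(benzyloxy)-6-hydroxy-3,4,5-trimethoxyphenyl]-3-[4-(benzyloxy)phenyl]prop-2-yn-1-one | O=C(C#Cc1ccc(OCc2ccccc2)cc1)c1c(O)c(OC)c(OC)c(OC)c1OCc1ccccc1
F2 | step 8 | 5-(benzyloxy)-2-[4-(benzyloxy)phenyl]-6,7,8-trimethoxy-4H-chromen-4-one | O=c1cc(-c2ccc(OCc3ccccc3)cc2)oc2c(OC)c(OC)c(OC)c(OCc3ccccc3)c12
F3 | step 8 | {5-(benzyloxy)-2-[4-(benzyloxy)phenyl]-6,7,8-trimethoxy-4-oxo-4H-chromen-3-yl}lithium | [Li]c1c(-c2ccc(OCc3ccccc3)cc2)oc2c(OC)c(OC)c(OC)c(OCc3ccccc3)c2c1=O
F4 | step 9 | 3,5-bis(benzyloxy)-2-[4-(benzyloxy)phenyl]-6,7,8-trimethoxy-4H-chromen-4-one | O=c1c(OCc2ccccc2)c(-c2ccc(OCc3ccccc3)cc2)oc2c(OC)c(OC)c(OC)c(OCc3ccccc3)c12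
F5 | step 2 | 2,2'-(4,5,6-trimethoxy-1,3-phenylene)bis(4,4,5,5-tetramethyl-1,3,2-dioxaborolane) | COc1c(B2OC(C)(C)C(C)(C)O2)cc(B2OC(C)(C)C(C)(C)O2)c(OC)c1OC
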